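At 2.50 h the north run holds more target than the east run, 31 % against 22 %.

| flask | substrate | gas phase | catalyst | remark | time |
|---|---|---|---|---|---|
| east | 0.20 M | 170 mM (held) | 0.05 mol% | run made earlier |  |
| north | 0.80 M | 170 mM (held) | 0.05 mol% | run made earlier |  |
| amber | 0.40 M | 170 mM (held) | 0.05 mol% |  | 3.0 h |
| teal | 0.40 M | 170 mM (held) | 0.05 mol% |  | 2.0 h |

- east (time / h: target / %): 0.167: 0; 0.500: 5; 0.833: 3; 1.33: 6; 2.00: 14; 2.50: 22
- north (time / h: target / %): 0.167: 2; 0.500: 3; 0.833: 11; 1.33: 19; 2.00: 24; 2.50: 31

(each reading ± 1.5 percentage points)

- what was read earlier has a scatter of 1.5 percentage points, one standard deviation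
- at the start none of the gas phase is in solution

- which one finishes higher in amount of target, in percent of the substrate charged ("neither" within 2 percentage points) (amber / teal / neither)
- amount of target at the end, in percent of the substrate charged, amber
- amount of target at the end, in percent of the substrate charged, teal

The east run gains 16 percentage points between 1.33 h and 2.50 h, which puts at 7.31 h the clearing time: the time a straight climb at that pace takes to cross the whole charge. Running that line back from the last readings gives a lag (induction period) of 0.891 h in the east run and 0.233 h in the north run, both readings with their scatter. Our 0.40 M is twice the east strength and half the north one, so we take the geometric mean, 0.456 h.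

| Rung | Time | Share of clearing time | The flask |
|---|---|---|---|
| lag | 0.456 h | 6.24 % | target just starting |
| teal stops | 2.0 h | 27.4 % | on the straight stretch |
| amber stops | 3.0 h | 41.0 % | on the straight stretch |
| clearing time | 7.31 h | whole | the line has reached the charge |

Teal stops later than 0.456 h and amber earlier than 7.31 h, so we reckon target in each flask as the time after 0.456 h over the clearing time: 21.1 % for teal and 34.8 % for amber.

The forecast says amber, with 34 % (28 % to 40 %) for amber and 20 % (16 % to 24 %) for teal: “Amber is clearly higher because it simply runs longer under the same conditions.” Its lag at this strength is 0.5 to 0.6 h, ours 0.456 h, and our figures lie 1.1 points and 0.80 points above its own.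

The flask gives 33.2 % for amber and 22.3 % for teal, so amber finishes higher.

    gas phase ⇌ dissolved gas, rate k1*(csat - [dissolved gas]) (kL = 3.91 × 10⁻⁴ s⁻¹)
    substrate + dissolved gas + catalyst → catalyst + target (k = 2.07 M⁻² s⁻¹)
    target + catalyst ⇌ isomer of the product + catalyst, rate k3*[catalyst]*[target] forward; the back reaction follows from the equilibrium constant (K = 0.990, k = 0.125 M⁻¹ s⁻¹)

In teal, the half-life of target by the forward step to the isomer of the product alone is 7.7 h at 0.671 h, longer than the run's 2.0 h and close to the clearing time. At the end of teal, target is made 7.53 times faster than it goes over to the isomer of the product, each step taken net. A reading of teal at 8.0 h lies beyond the clearing time: there the straight line reads 103 % of the charge, while that flask holds 57.9 % target, 20.5 % isomer of the product and 22 % substrate.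

All runs were computed for an exercise; the scatter is artificial.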